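## Structural features

The target is a 3,5-dihydro-2H-benzofuran-6-one. Ring B (O1, C2, C3) is a dihydrofuran fused through C3a–C7a to ring A, a cyclohexa-2,4-dienone (C3a=C4, C7=C7a, C6=O) whose carbonyl carbon lies between the sp3 carbon C5 and the enol-ether carbon C7. C2 carries a 3,4,5-trimethoxyphenyl group and C3 a methyl group; these neighbouring stereocentres are (2S,3S), trans on ring B. The third stereocentre, C5 (R), is quaternary (allyl and methoxy) and is separated from C3 by the C3a=C4 double bond, so the ring-B centres can hardly bias it. Ring A is fully substituted except for C4–H and has four contiguous oxygen-bearing carbons (C7a, C7, C6, C5). The fragile parts are the 6-allyl-6-methoxycyclohexadienone (open to [3,3] shifts of the allyl group, acid-induced dienone–phenol rearrangement, loss of methanol and cycloaddition), the benzylic C2–O1 bond next to an electron-rich arene, and the electron-rich hydroquinone-type ring of the aromatic precursors. The real difficulty is to place the ring-A oxygens regiochemically on a trans-2-aryl-3-methyl dihydrofuran and to create C5 last. The key step uses the fact that O1–C7a and the C5 oxygen are para to each other with C3a and C4 between them: this is the pattern that a Fischer carbene carbon (C7a, alkoxy oxygen O1), an alkyne (C3a, C4), CO (C5) and a 1-methoxyvinyl group (C7, C6) deliver in a Dötz benzannulation.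

## Logic of the disconnections

20 to 18 and 19: the C5–CH2 bond of the allyl group is cut. The dienone is the least stable array, so it is made last and at low temperature from a flat phenol. This removes the quaternary stereocentre and the side chain and makes ring A aromatic. The forward oxidative allylation must choose C5 over C7 and C3a, and it cannot be expected to control the C5 configuration, so separation of epimers is accepted.

18 to 15: the C6–O bond is cut. C6 is the one ring position between two methoxy groups, so directed metalation can reach it. The precursor is a simple 5,7-dimethoxy arene. The lithiation must prefer C6 over C4, over the benzylic C2–H and C3–H, and over the trimethoxyphenyl ring.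

15 to 14: the O–CH3 bond at the C5 oxygen is cut. This reveals the phenol that the annulation produces. The methylation must be done under inert gas because 14 is an oxidisable hydroquinone monoether.

14 to 12: C7a–C3a, C4–C5 and C5–C6 are cut, which opens both rings. The gain is the largest in the route: an open-chain chromium carbene with only the two ring-B stereocentres, from which the annulation places O1, the C7 methoxy group, the C5 oxygen and the C3a carbon substituent in one operation. 12 needs no protecting group, and the 1-methoxy substituent makes the alkenyl carbene α-substituted, which is the more stable kind. The forward step must join the carbene carbon to the internal alkyne carbon, against the usual preference, must achieve alkyne binding with a two-atom tether, and must leave C2 and C3 untouched.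

12 to 10 and 5: the bond between the carbene carbon and oxygen (future C7a–O1) is cut. The C2–O bond of the alcohol is never broken, so its configuration is carried over. A hindered secondary benzylic alcohol must attack the carbene carbon and not the vinyl terminus.

10 to 6 and 7: the bond between the vinyl carbon and the former CO carbon (future C7–C7a) is cut, leading back to lithiated methyl vinyl ether and chromium hexacarbonyl.

5 to 2 and 3: the bond between the carbinol carbon and the propargylic carbon (future C2–C3) is cut. This single C–C bond formation sets both stereocentres. It demands anti selectivity and clean chirality transfer from the propargylic mesylate, with attack on the Si face of the aldehyde.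

2 to 1: the O–S bond is cut; the stereocentre of the commercial alcohol is not involved.

## Other disconnections considered

Alternative 1: The C2–C3 bond of ring B is cut. In the forward sense methyl 2-diazo-2-{4-[(tert-butyldimethylsilyl)oxy]-3-methoxy-2-[(3,4,5-trimethoxybenzyl)oxy]phenyl}acetate A1 would be decomposed by the chiral divalent rhodium carboxylate Rh2(R-PTTL)4 or its enantiomer, and the carbenoid would insert into the benzylic ether C–H to give the cis ester A2.
- In its favour: it is catalytic in the chiral source, and this reaction type is established for 2-aryl-2,3-dihydrobenzofuran-3-carboxylates. On precedent and on metal economy it is better than the chosen plan, which uses stoichiometric chromium and an untested tether length.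
- Against it here: A2 is cis and carries an ester, so C3 must be epimerised and the ester reduced to methyl in about three operations. Ring A of A2 has oxygen at C6 and C7 but hydrogen at C5, so the C5 oxygen has still to be introduced before dearomatisation. A diazo compound must be handled.
- Comparison: on structure the two plans are about equal in what ring A lacks (the chosen plan lacks the C6 oxygen after its key step, this one the C5 oxygen), but the chosen plan delivers the methyl group and the trans relationship directly. On mechanism a single catalyst-controlled C–H insertion is more predictable than a multi-event chromium cascade. On step economy the alternative is longer by roughly four to five operations after its key step.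

Alternative 2: The O1–C7a and C7–O bonds are cut. LiTMP would deprotonate the hydroxyl group and C7 of (1S,2S)-2-[2-fluoro-5-methoxy-4-(methoxymethoxy)phenyl]-1-(3,4,5-trimethoxyphenyl)propan-1-ol A3; loss of LiF would give the C7–C7a aryne, the alkoxide would add at C7a, and the C7 aryllithium would be oxidised through B(OMe)3 and H2O2 to the phenol A4.
- In its favour: one operation closes ring B and oxygenates C7, and A4 already has all three ring-A oxygens. O-Methylation and removal of the methoxymethyl group would lead to 18, so the last step is shared. No chromium is needed, and intramolecular alkoxide addition to arynes is a known reaction type. On these points it is better than the chosen plan. On enforced regiochemistry (a tether that allows only the five-membered ring) the two are equal.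
- Against it here: A3 is an enantiopure anti-1,2-diarylpropanol. Its asymmetric synthesis (auxiliary aldol, deoxygenation, a fluoroarene building block) would need about twice as many steps as the four that lead to 12. A strong amide base must spare the benzylic positions, and acid removal of the acetal must spare the benzylic ether.
- Comparison: structurally it reaches 18 without a separate C6 hydroxylation; mechanistically it uses only known steps; in step economy it is equal after the key step and clearly worse before it.

Alternative 3: The C3–C3a bond is cut by thinking of ring B as a contracted pyranone. PhI(OAc)2 with HC(OMe)3 and H2SO4 would convert (2S)-7-(benzyloxy)-8-methoxy-2-(3,4,5-trimethoxyphenyl)chroman-4-one A5 into the trans ester A6 by a 1,2-shift of ring A from the carbonyl carbon to C3.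
- In its favour: the trans relationship comes directly, which equals the chosen plan and is better than Alternative 1. The flavanone skeleton is cheap to assemble, no diazo compound or chromium is involved, and the ring contraction is a known reaction of flavanones.
- Against it here: a (2S)-flavanone can lose configurational purity under strong acid by reversible opening of the pyranone. The electron-rich 2-aryl group can compete as the migrating group or promote dehydrogenation. As in Alternative 1 the ester must become a methyl group and C5 carries hydrogen.
- Comparison: on structure it is the equal of the chosen plan for C2/C3 but lacks the C5 oxygen. On mechanism it rests on a known trivalent-iodine rearrangement, with a real risk to the enantiomeric purity that the chosen plan does not have at this stage. On step economy it needs about five more operations after the key step.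

Key step: step 5

Assumption 1: the chirality transfer in step 2 is taken to follow the accepted course of the Marshall propargylation (anti SN2' palladation, retentive transfer to zinc, syn SE2' addition), which makes (R)-1 the enantiomer that leads to (1S,2S)-5.

Assumption 2: a step is counted per isolated product; compounds that react on in the flask are numbered but not counted.

Remark: 12 and 14 have (S) at both ring-B carbons (trans), as 20 has; the third centre of 20, C5 (R), is created only in step 8.

## Route

Step 1
Reactants: 1 (R)-but-3-yn-2-ol
Product: 2 (R)-but-3-yn-2-yl methanesulfonate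
Conditions: MsCl, Et3N, CH2Cl2, −78 to 0 °C
Reagents that add atoms: methanesulfonyl chloride, CS(=O)(=O)Cl
Why: Sulfonylation at oxygen of a secondary propargylic alcohol; no bond to the stereocentre is broken, so (R) is retained, and the volatile mesylate is used without storage.

Step 2
Reactants: 2 (R)-but-3-yn-2-yl methanesulfonate; 3 3,4,5-trimethoxybenzaldehyde
Product: 5 (1S,2S)-2-methyl-1-(3,4,5-trimethoxyphenyl)but-3-yn-1-ol, via allenylzinc 4 (not isolated)
Conditions: Pd(OAc)2 (5 mol %), PPh3 (5 mol %), Et2Zn (3 equiv), THF, −78 to −20 °C; aq NH4Cl
Reagents that add atoms: none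
Why: Marshall propargylation: zerovalent palladium formed in the flask ionises 2 by anti SN2' attack, transfer to zinc gives the (P)-allenylzinc 4, and 4 adds to the Si face of 3 through a cyclic SE2' transition state with the aryl group anti to the allenyl methyl; the methyl-bearing centre (S) is set by chirality transfer from 2 and the carbinol centre (S) by the anti preference, and the minor syn isomer is removed by chromatography.

Step 3
Reactants: 6 methyl vinyl ether; 7 chromium hexacarbonyl Cr(CO)6
Product: 10 tetramethylammonium pentacarbonyl(2-methoxy-1-oxidoprop-2-en-1-ylidene)chromate, via (1-methoxyethenyl)lithium 8 (not isolated), via lithium acylate 9 (not isolated)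
Conditions: t-BuLi, THF, −78 to 0 °C; Cr(CO)6, Et2O, 0 °C to rt; Me4NBr, H2O
Reagents that add atoms: tetramethylammonium bromide, C[N+](C)(C)C.[Br-]
Why: α-Lithiation of the enol ether followed by addition of the vinyllithium to a CO ligand is the first half of the Fischer carbene synthesis; cation exchange gives a weighable acylate salt that dissolves in CH2Cl2, and α-alkoxyvinyl acylates of this kind are known.

Step 4
Reactants: 10 tetramethylammonium pentacarbonyl(2-methoxy-1-oxidoprop-2-en-1-ylidene)chromate; 5 (1S,2S)-2-methyl-1-(3,4,5-trimethoxyphenyl)but-3-yn-1-ol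
Product: 12 pentacarbonyl{(1-methoxyethenyl)[(1S,2S)-2-methyl-1-(3,4,5-trimethoxyphenyl)but-3-yn-1-yloxy]methylidene}chromium, via acetoxycarbene complex 11 (not isolated)
Conditions: AcBr, CH2Cl2, −40 °C; then 5, −40 to −10 °C; rapid chromatography under N2
Reagents that add atoms: none
Why: O-Acylation of the acylate gives the strongly electrophilic acyloxycarbene, and addition–elimination of the alcohol at the carbene carbon is the standard way to Fischer carbenes of secondary alcohols; the C–O bond of 5 is not broken, so both stereocentres are retained, and the α-methoxy group lowers the acceptor character of the vinyl terminus towards conjugate addition.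

Step 5
Reactants: 12 pentacarbonyl{(1-methoxyethenyl)[(1S,2S)-2-methyl-1-(3,4,5-trimethoxyphenyl)but-3-yn-1-yloxy]methylidene}chromium
Product: 14 (2S,3S)-7-methoxy-3-methyl-2-(3,4,5-trimethoxyphenyl)-2,3-dihydro-1-benzofuran-5-ol, via tricarbonylchromium phenol complex 13 (not isolated)
Conditions: THF (0.005 M, degassed), 55 °C, Ar; then air, MeCN, rt
Reagents that add atoms: none
Why: Proposed new method: thermal loss of one CO from the zerovalent chromium carbene 12 lets the tethered alkyne bind cis to the carbene, and insertion into the chromium–carbon double bond joins C7a to the internal alkyne carbon C3a, which closes ring B in the exo mode as a five-membered ring. CO insertion at the new carbene carbon C4 gives a chromium-bound dienylketene whose ketene carbon is C5, and six-electron electrocyclisation onto the methoxyvinyl terminus C6 followed by tautomerisation closes and aromatises ring A to give 13, which air decomplexes to 14. The closest known reaction type is the intramolecular Dötz benzannulation with the alkyne tethered through the carbene heteroatom, established for longer tethers and simple alkenyl carbenes. Two further analogies support it: the chelate size required here matches that of known but-3-enyloxycarbene–alkene chelates, and α-alkoxyvinyl carbenes are known benzannulation partners. No stereocentre is formed, and C2 and C3 are spectators under neutral, non-ionising conditions. The selectivity needed is regiochemical (C7a to C3a, opposite to the usual preference of a 1-alkyne) and the two-atom tether secures it, because the other insertion mode could only lead to an impossibly strained meta-bridged arene. Phenol formation is favoured by chromium, an alkenyl carbene and a donor solvent, and high dilution suppresses intermolecular alkyne insertion.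

Step 6
Reactants: 14 (2S,3S)-7-methoxy-3-methyl-2-(3,4,5-trimethoxyphenyl)-2,3-dihydro-1-benzofuran-5-ol
Product: 15 (2S,3S)-5,7-dimethoxy-3-methyl-2-(3,4,5-trimethoxyphenyl)-2,3-dihydro-1-benzofuran
Conditions: MeI, K2CO3, acetone, reflux, N2
Reagents that add atoms: iodomethane, CI
Why: Williamson O-methylation of the only acidic hydroxyl group; it protects the hydroquinone monoether against oxidation and provides the second methoxy director for step 7.

Step 7
Reactants: 15 (2S,3S)-5,7-dimethoxy-3-methyl-2-(3,4,5-trimethoxyphenyl)-2,3-dihydro-1-benzofuran
Product: 18 (2S,3S)-5,7-dimethoxy-3-methyl-2-(3,4,5-trimethoxyphenyl)-2,3-dihydro-1-benzofuran-6-ol, via aryllithium 16 (not isolated), via dimethyl arylboronate 17 (not isolated)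
Conditions: n-BuLi, THF, 0 °C; B(OMe)3, −78 °C to rt; H2O2, AcOH, 0 °C
Reagents that add atoms: hydrogen peroxide, OO
Why: Directed ortho-metalation: C6–H lies between two methoxy groups and should be by far the most kinetically acidic site, ahead of C4–H, the ring-B C–H bonds and the trimethoxyphenyl ring; borylation and oxidation of the aryl boronate (aryl shift from boron to oxygen) place the hydroxyl group at the same carbon without touching C2 or C3.

Step 8
Reactants: 18 (2S,3S)-5,7-dimethoxy-3-methyl-2-(3,4,5-trimethoxyphenyl)-2,3-dihydro-1-benzofuran-6-ol; 19 allyltrimethylsilane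
Product: 20 (2S,3S,5R)-5,7-dimethoxy-3-methyl-5-(prop-2-en-1-yl)-2-(3,4,5-trimethoxyphenyl)-3,5-dihydro-1-benzofuran-6(2H)-one
Conditions: PhI(OCOCF3)2, 19 (5 equiv), CH2Cl2, −78 to −40 °C; aq NaHCO3; chromatographic separation of the C5 epimers
Reagents that add atoms: none
Why: Oxidative dearomatisation of a 2-alkoxyarenol by trivalent iodine with an allylsilane as carbon nucleophile (Hosomi–Sakurai type) is a known reaction type: ligand exchange at iodine and loss of PhI make ring A electrophilic at the methoxy-bearing ortho carbons, and C5 should be preferred over C7 (crowded by the fully substituted C7a) and over the para carbon C3a (no oxygen to stabilise the charge). The remote C2 and C3 centres cannot be expected to control the new C5 centre, so both epimers should form and the (5R) isomer 20 is isolated by chromatography; the low temperature guards the allyl dienone against [3,3] shifts.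

## Compound list

1 | (R)-but-3-yn-2-ol | C#C[C@@H](C)O | starting material
2 | (R)-but-3-yn-2-yl methanesulfonate | C#C[C@@H](C)OS(C)(=O)=O | intermediate
3 | 3,4,5-trimethoxybenzaldehyde | COc1cc(C=O)cc(OC)c1OC | starting material
4 | (P)-buta-1,2-dien-1-yl(ethyl)zinc (aS axis) | CC[Zn]C([H])=[C@@]=C([H])C | intermediate
5 | (1S,2S)-2-methyl-1-(3,4,5-trimethoxyphenyl)but-3-yn-1-ol | O[C@H](c1cc(OC)c(OC)c(OC)c1)[C@H](C#C)C | intermediate
6 | methyl vinyl ether | C=COC | starting material
7 | chromium hexacarbonyl, Cr(CO)6 | O=C=[Cr](=C=O)(=C=O)(=C=O)(=C=O)=C=O | starting material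
8 | (1-methoxyethenyl)lithium | [Li]C(=C)OC | intermediate
9 | lithium pentacarbonyl(2-methoxy-1-oxidoprop-2-en-1-ylidene)chromate | [Li+].C=C(OC)C([O-])=[Cr](=C=O)(=C=O)(=C=O)(=C=O)=C=O | intermediate
10 | tetramethylammonium pentacarbonyl(2-methoxy-1-oxidoprop-2-en-1-ylidene)chromate | C[N+](C)(C)C.C=C(OC)C([O-])=[Cr](=C=O)(=C=O)(=C=O)(=C=O)=C=O | intermediate
11 | pentacarbonyl[acetoxy(1-methoxyethenyl)methylidene]chromium | C=C(OC)C(OC(C)=O)=[Cr](=C=O)(=C=O)(=C=O)(=C=O)=C=O | intermediate
12 | pentacarbonyl{(1-methoxyethenyl)[(1S,2S)-2-methyl-1-(3,4,5-trimethoxyphenyl)but-3-yn-1-yloxy]methylidene}chromium | C=C(OC)C(=[Cr](=C=O)(=C=O)(=C=O)(=C=O)=C=O)O[C@H](c1cc(OC)c(OC)c(OC)c1)[C@H](C#C)C | intermediate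
13 | tricarbonyl{η6-[(2S,3S)-7-methoxy-3-methyl-2-(3,4,5-trimethoxyphenyl)-2,3-dihydro-1-benzofuran-5-ol]}chromium, chromium on ring A (written as ligand plus Cr(CO)3 fragment) | COc1cc(O)cc2c1O[C@H](c1cc(OC)c(OC)c(OC)c1)[C@H]2C.[Cr](=C=O)(=C=O)=C=O | intermediate
14 | (2S,3S)-7-methoxy-3-methyl-2-(3,4,5-trimethoxyphenyl)-2,3-dihydro-1-benzofuran-5-ol | COc1cc(O)cc2c1O[C@H](c1cc(OC)c(OC)c(OC)c1)[C@H]2C | intermediate
15 | (2S,3S)-5,7-dimethoxy-3-methyl-2-(3,4,5-trimethoxyphenyl)-2,3-dihydro-1-benzofuran | COc1cc(OC)cc2c1O[C@H](c1cc(OC)c(OC)c(OC)c1)[C@H]2C | intermediate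
16 | [(2S,3S)-5,7-dimethoxy-3-methyl-2-(3,4,5-trimethoxyphenyl)-2,3-dihydro-1-benzofuran-6-yl]lithium | COc1c([Li])c(OC)cc2c1O[C@H](c1cc(OC)c(OC)c(OC)c1)[C@H]2C | intermediate
17 | dimethyl [(2S,3S)-5,7-dimethoxy-3-methyl-2-(3,4,5-trimethoxyphenyl)-2,3-dihydro-1-benzofuran-6-yl]boronate | COB(OC)c1c(OC)cc2c(c1OC)O[C@H](c1cc(OC)c(OC)c(OC)c1)[C@H]2C | intermediate
18 | (2S,3S)-5,7-dimethoxy-3-methyl-2-(3,4,5-trimethoxyphenyl)-2,3-dihydro-1-benzofuran-6-ol | COc1cc2c(c(OC)c1O)O[C@H](c1cc(OC)c(OC)c(OC)c1)[C@H]2C | intermediate
19 | allyltrimethylsilane | C=CC[Si](C)(C)C | starting material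
20 | (2S,3S,5R)-5,7-dimethoxy-3-methyl-5-(prop-2-en-1-yl)-2-(3,4,5-trimethoxyphenyl)-3,5-dihydro-1-benzofuran-6(2H)-one | C=CC[C@@]1(OC)C=C2C(=C(OC)C1=O)O[C@H](c1cc(OC)c(OC)c(OC)c1)[C@H]2C | target

## Step count and least certain steps

Total: 8 steps. Longest linear sequence: 7 steps (1, 2, 4, 5, 6, 7, 8); step 3 is a one-step branch that joins at step 4.

Step 5 (key step, proposed new method).
- What may go wrong: the short tether may not let the alkyne reach the site cis to the carbene after CO loss, so that intermolecular alkyne insertion and oligomerisation take over. The benzylic C2–O bond of the electron-rich carbene "ester" may ionise, with loss of the alkoxy group or erosion of configuration at C2. Cyclisation without CO insertion may compete.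
- Fallback by known chemistry, from 3 to 15:
  - Commercial 3,5-dimethoxyphenylacetic acid is brominated ortho to the side chain (NBS, MeCN) to give 2-(2-bromo-3,5-dimethoxyphenyl)acetic acid F1.
  - Activation with pivaloyl chloride/Et3N and acylation of lithiated (S)-4-benzyloxazolidin-2-one gives (4S)-4-benzyl-3-[2-(2-bromo-3,5-dimethoxyphenyl)acetyl]-1,3-oxazolidin-2-one F2.
  - Evans syn aldol reaction of F2 with 3 (Bu2BOTf, i-Pr2NEt, CH2Cl2, −78 °C) gives (4S)-4-benzyl-3-[(2S,3S)-2-(2-bromo-3,5-dimethoxyphenyl)-3-hydroxy-3-(3,4,5-trimethoxyphenyl)propanoyl]-1,3-oxazolidin-2-one F3.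
  - LiBH4 (THF, H2O) removes the auxiliary to give (1S,2R)-2-(2-bromo-3,5-dimethoxyphenyl)-1-(3,4,5-trimethoxyphenyl)propane-1,3-diol F4.
  - TsCl, Et3N and catalytic DMAP sulfonylate the primary hydroxyl group to give (2R,3S)-2-(2-bromo-3,5-dimethoxyphenyl)-3-hydroxy-3-(3,4,5-trimethoxyphenyl)propyl 4-methylbenzenesulfonate F5.
  - LiEt3BH reduces the tosylate to the methyl group of (1S,2S)-2-(2-bromo-3,5-dimethoxyphenyl)-1-(3,4,5-trimethoxyphenyl)propan-1-ol F6.
  - Intramolecular Ullmann etherification (CuI, 1,10-phenanthroline, Cs2CO3, toluene, 110 °C) closes ring B with retention at both centres and rejoins the route at 15, before step 7.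

Step 8.
- What may go wrong: the allylsilane may attack C7 or the para carbon C3a instead of C5; the β-silyl cation may be captured by the carbonyl oxygen instead of losing silicon; and facial selectivity at C5 is expected to be poor because the controlling centres are remote.
- Fallback, from 18 to 20: the oxidation and the C–C bond formation are separated. PhI(OAc)2 in MeOH at 0 °C converts 18 into the ortho-quinone monoketal (2S,3S)-5,5,7-trimethoxy-3-methyl-2-(3,4,5-trimethoxyphenyl)-3,5-dihydro-1-benzofuran-6(2H)-one F7 (a regioisomeric ketal would ionise to the same cation). BF3·OEt2 and 19 in CH2Cl2 at −78 °C then replace one ketal methoxy group by allyl in a Hosomi–Sakurai substitution, rejoining the route at 20. The C5 epimers must still be separated; this fallback does not cure the facial problem.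

Step 4.
- What may go wrong: the hindered secondary alcohol may add to the vinyl terminus instead of the carbene carbon, or the acyloxycarbene may decompose before the exchange is complete.
- Fallback, from 10 to 12: MeOTf (CH2Cl2, 0 °C) gives the isolable pentacarbonyl[methoxy(1-methoxyethenyl)methylidene]chromium F8. Alkoxide-catalysed alkoxy exchange with 5 (NaH catalytic, THF, methanol removed under reduced pressure) then delivers 12, so that a purified, stable electrophile replaces the transient one.

Step 2.
- What may go wrong: the anti preference may erode with an aromatic aldehyde, and the allenylzinc may partly racemise before addition.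
- Fallback, from 3 to 5, with reagent control:
  - Brown crotylation with (E)-crotyldiisopinocampheylborane made from (−)-B-methoxydiisopinocampheylborane (Si-face attack; BF3·OEt2, −78 °C; NaOH, H2O2) gives (1S,2S)-2-methyl-1-(3,4,5-trimethoxyphenyl)but-3-en-1-ol F9.
  - TBSCl and imidazole give tert-butyl(dimethyl){[(1S,2S)-2-methyl-1-(3,4,5-trimethoxyphenyl)but-3-en-1-yl]oxy}silane F10.
  - Lemieux–Johnson cleavage (OsO4 catalytic, NaIO4, 2,6-lutidine) gives (2R,3S)-3-[(tert-butyldimethylsilyl)oxy]-2-methyl-3-(3,4,5-trimethoxyphenyl)propanal F11.
  - Ohira–Bestmann homologation (dimethyl 1-diazo-2-oxopropylphosphonate, K2CO3, MeOH) gives tert-butyl(dimethyl){[(1S,2S)-2-methyl-1-(3,4,5-trimethoxyphenyl)but-3-yn-1-yl]oxy}silane F12.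
  - Bu4NF in THF removes the silyl group and rejoins the route at 5.

## Further compounds

F1 | step 5 | 2-(2-bromo-3,5-dimethoxyphenyl)acetic acid | OC(=O)Cc1cc(OC)cc(OC)c1Br
F2 | step 5 | (4S)-4-benzyl-3-[2-(2-bromo-3,5-dimethoxyphenyl)acetyl]-1,3-oxazolidin-2-one | O=C(Cc1cc(OC)cc(OC)c1Br)N1[C@@H](Cc2ccccc2)COC1=O
F3 | step 5 | (4S)-4-benzyl-3-[(2S,3S)-2-(2-bromo-3,5-dimethoxyphenyl)-3-hydroxy-3-(3,4,5-trimethoxyphenyl)propanoyl]-1,3-oxazolidin-2-one | O=C([C@@H](c1cc(OC)cc(OC)c1Br)[C@H](O)c1cc(OC)c(OC)c(OC)c1)N1[C@@H](Cc2ccccc2)COC1=O
F4 | step 5 | (1S,2R)-2-(2-bromo-3,5-dimethoxyphenyl)-1-(3,4,5-trimethoxyphenyl)propane-1,3-diol | O[C@H](c1cc(OC)c(OC)c(OC)c1)[C@H](c1cc(OC)cc(OC)c1Br)CO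
F5 | step 5 | (2R,3S)-2-(2-bromo-3,5-dimethoxyphenyl)-3-hydroxy-3-(3,4,5-trimethoxyphenyl)propyl 4-methylbenzenesulfonate | O[C@H](c1cc(OC)c(OC)c(OC)c1)[C@H](c1cc(OC)cc(OC)c1Br)COS(=O)(=O)c1ccc(C)cc1
F6 | step 5 | (1S,2S)-2-(2-bromo-3,5-dimethoxyphenyl)-1-(3,4,5-trimethoxyphenyl)propan-1-ol | O[C@H](c1cc(OC)c(OC)c(OC)c1)[C@H](c1cc(OC)cc(OC)c1Br)C
F7 | step 8 | (2S,3S)-5,5,7-trimethoxy-3-methyl-2-(3,4,5-trimethoxyphenyl)-3,5-dihydro-1-benzofuran-6(2H)-one | COC1(OC)C=C2C(=C(OC)C1=O)O[C@H](c1cc(OC)c(OC)c(OC)c1)[C@H]2C
F8 | step 4 | pentacarbonyl[methoxy(1-methoxyethenyl)methylidene]chromium | C=C(OC)C(OC)=[Cr](=C=O)(=C=O)(=C=O)(=C=O)=C=O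
F9 | step 2 | (1S,2S)-2-methyl-1-(3,4,5-trimethoxyphenyl)but-3-en-1-ol | O[C@H](c1cc(OC)c(OC)c(OC)c1)[C@H](C=C)C
F10 | step 2 | tert-butyl(dimethyl){[(1S,2S)-2-methyl-1-(3,4,5-trimethoxyphenyl)but-3-en-1-yl]oxy}silane | CC(C)(C)[Si](C)(C)O[C@H](c1cc(OC)c(OC)c(OC)c1)[C@H](C=C)C
F11 | step 2 | (2R,3S)-3-[(tert-butyldimethylsilyl)oxy]-2-methyl-3-(3,4,5-trimethoxyphenyl)propanal | CC(C)(C)[Si](C)(C)O[C@H](c1cc(OC)c(OC)c(OC)c1)[C@H](C=O)C
F12 | step 2 | tert-butyl(dimethyl){[(1S,2S)-2-methyl-1-(3,4,5-trimethoxyphenyl)but-3-yn-1-yl]oxy}silane | CC(C)(C)[Si](C)(C)O[C@H](c1cc(OC)c(OC)c(OC)c1)[C@H](C#C)C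
A1 | alternative 1 | methyl 2-diazo-2-{4-[(tert-butyldimethylsilyl)oxy]-3-methoxy-2-[(3,4,5-trimethoxybenzyl)oxy]phenyl}acetate | COC(=O)C(=[N+]=[N-])c1ccc(O[Si](C)(C)C(C)(C)C)c(OC)c1OCc1cc(OC)c(OC)c(OC)c1
A2 | alternative 1 | methyl (2S,3R)-6-[(tert-butyldimethylsilyl)oxy]-7-methoxy-2-(3,4,5-trimethoxyphenyl)-2,3-dihydro-1-benzofuran-3-carboxylate (2,3-cis) | CC(C)(C)[Si](C)(C)Oc1ccc2c(c1OC)O[C@H](c1cc(OC)c(OC)c(OC)c1)[C@@H]2C(=O)OC
A3 | alternative 2 | (1S,2S)-2-[2-fluoro-5-methoxy-4-(methoxymethoxy)phenyl]-1-(3,4,5-trimethoxyphenyl)propan-1-ol | O[C@H](c1cc(OC)c(OC)c(OC)c1)[C@H](c1cc(OC)c(OCOC)cc1F)C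
A4 | alternative 2 | (2S,3S)-5-methoxy-6-(methoxymethoxy)-3-methyl-2-(3,4,5-trimethoxyphenyl)-2,3-dihydro-1-benzofuran-7-ol | COCOc1c(OC)cc2c(c1O)O[C@H](c1cc(OC)c(OC)c(OC)c1)[C@H]2C
A5 | alternative 3 | (2S)-7-(benzyloxy)-8-methoxy-2-(3,4,5-trimethoxyphenyl)chroman-4-one | O=C1C[C@@H](c2cc(OC)c(OC)c(OC)c2)Oc2c1ccc(OCc1ccccc1)c2OC
A6 | alternative 3 | methyl (2S,3S)-6-(benzyloxy)-7-methoxy-2-(3,4,5-trimethoxyphenyl)-2,3-dihydro-1-benzofuran-3-carboxylate (2,3-trans) | c1ccccc1COc1ccc2c(c1OC)O[C@H](c1cc(OC)c(OC)c(OC)c1)[C@H]2C(=O)OC
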